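## Retrosynthetic overview
1. The target comes from its 7-O-(1,1-dimethylallyl) ether by a retro-aromatic Claisen shift (C8–CH2 bond). The ether masks the 7-OH and also carries the prenyl carbons.
2. Ring C comes from one radical [4+2] annulation of a salicylaldehyde with a styrene. Aroyl-radical addition forms C3–C4, and capture of the benzylic radical at a chiral copper centre forms O1–C2 and sets C2.
3. The salicylaldehyde comes from resorcinol (ring A), DMF (C4) and 2-methylbut-3-en-2-ol (C5 unit).
4. The styrene comes from 4-bromophenol (ring B), 3-methylbut-2-enal (pyran ring) and vinyltrifluoroborate (C2 and C3).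
5. Ring order: rings A and B are bought, the chromene pyran ring is closed first and ring C last. The prenyl group appears in the final step.

Assumption: the sense of induction of the new copper step cannot be known in advance, so (S,S)-tBu-Box is written, and the (R,R)-ligand is used instead if the first analytical run gives the (2R) product.

## Route

Step 1
Reactants: 1 resorcinol
Product: 3 2,4-dihydroxybenzaldehyde, via aryl iminium chloride 2 (not isolated)
Conditions: POCl3 (1.2 equiv), DMF (1.3 equiv), MeCN, −15 → 25 °C; then H2O, 50 °C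
Reagents that add atoms: N,N-dimethylformamide, CN(C)C=O (formyl carbon); water, O (carbonyl oxygen); phosphoryl chloride, O=P(Cl)(Cl)Cl (chloride counter-ion of 2 only)
Why: In this Vilsmeier–Haack formylation the chloroiminium salt attacks the most nucleophilic ring position (para to one OH, ortho to the other) and water hydrolyses iminium salt 2, with no stereocentre formed.

Step 2
Reactants: 3 2,4-dihydroxybenzaldehyde (1.0 equiv); 4 2-methylbut-3-en-2-ol (1.1 equiv)
Product: 6 2-hydroxy-4-[(2-methylbut-3-en-2-yl)oxy]benzaldehyde, via tert-prenyl tert-butyl carbonate 5 (not isolated)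
Conditions: 4, nBuLi (1.05 equiv), THF, −78 → 0 °C; Boc2O (1.05 equiv), 0 → 20 °C, 2 h; then 3, Pd(PPh3)4 (2 mol %), 0 °C, 1–2 h; pH 7 buffer work-up
Reagents that add atoms: di-tert-butyl dicarbonate, CC(C)(C)OC(=O)OC(=O)OC(C)(C)C (atoms held only in intermediate 5)
Why: Carbonate formation is followed by Tsuji–Trost O-allylation, in which zerovalent palladium ionises 5, the departing tert-butyl carbonate supplies the base, and under kinetic control at 0 °C the phenoxide attacks the tertiary, more cation-like allyl terminus; only the more acidic, unchelated 4-OH reacts because the 2-OH is tied to the formyl oxygen, and no stereocentre is formed.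

Step 3
Reactants: 7 4-bromophenol; 8 3-methylbut-2-enal
Product: 11 6-bromo-2,2-dimethyl-2H-chromene, via benzodioxaborinine 9 (not isolated), via ortho-quinone methide 10 (not isolated)
Conditions: PhB(OH)2 (1.0 equiv), AcOH, toluene, reflux, Dean–Stark, 24 h
Reagents that add atoms: phenylboronic acid, OB(O)c1ccccc1 (held only in intermediate 9, released again)
Why: A boronic-acid-templated ortho-hydroxyalkylation (Nagata type) gives 9, which loses PhB(OH)2 on heating to give 10, and an oxa-6π electrocyclisation closes the pyran ring; the para bromine leaves only two equivalent ortho positions, and no stereocentre is formed.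

Step 4
Reactants: 11 6-bromo-2,2-dimethyl-2H-chromene; 12 potassium vinyltrifluoroborate
Product: 13 6-ethenyl-2,2-dimethyl-2H-chromene
Conditions: PdCl2 (2 mol %), PPh3 (6 mol %), Cs2CO3 (3 equiv), THF/H2O 9:1, 85 °C (sealed), 20 h; used fresh after a short silica plug
Reagents that add atoms: none
Why: This Suzuki–Miyaura vinylation under Molander conditions proceeds by oxidative addition into the aryl C–Br bond, transmetalation from the slowly hydrolysed trifluoroborate and reductive elimination, while the hindered chromene alkene is a spectator and no stereocentre is formed.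

Step 5 (key step)
Reactants: 6 2-hydroxy-4-[(2-methylbut-3-en-2-yl)oxy]benzaldehyde (1.5 equiv, excess recovered); 13 6-ethenyl-2,2-dimethyl-2H-chromene (1.0 equiv)
Product: 16 (2S)-2-(2,2-dimethyl-2H-chromen-6-yl)-7-[(2-methylbut-3-en-2-yl)oxy]chroman-4-one, via aroyl radical 14 (not isolated), via benzylic radical 15 (not isolated)
Conditions: Cu(MeCN)4PF6 (10 mol %), (S,S)-tBu-Box (12 mol %), PhCO3tBu (1.2 equiv, syringe pump 6 h), PhCF3/MeCN 10:1, 30 °C, Ar
Reagents that add atoms: none
Why: Proposed new method: monovalent copper splits the perester into a divalent copper benzoate and tBuO•, which abstracts the formyl hydrogen of 6 (the only weak X–H bond present, since neither partner has an allylic or benzylic hydrogen and the 2-OH is strengthened by its hydrogen bond to the carbonyl group); the nucleophilic aroyl radical 14 adds to the open CH2 terminus of styrene 13 (C3–C4 bond) much faster than to the hindered chromene alkene or the unactivated ether alkene; benzylic radical 15 is caught by Box-bound divalent copper, its own phenol replaces benzoate so that the 2-oxidoaryl ketone sits as a two-point O,O-chelate, and C–O reductive elimination from trivalent copper closes ring C and sets C2 inside the chiral pocket while returning monovalent copper; the closest known reaction types are the asymmetric Kharasch–Sosnovsky C–O coupling, the Cu/Box radical oxyfunctionalisation of styrenes carrying a pendant oxygen nucleophile, and the peroxide-driven radical acylation of styrenes with aldehydes.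

Step 6
Reactants: 16 (2S)-2-(2,2-dimethyl-2H-chromen-6-yl)-7-[(2-methylbut-3-en-2-yl)oxy]chroman-4-one
Product: 18 (2S)-2-(2,2-dimethyl-2H-chromen-6-yl)-7-hydroxy-8-(3-methylbut-2-en-1-yl)chroman-4-one, via ortho-dienone 17 (not isolated)
Conditions: o-xylene (degassed), 130 °C, sealed tube, 8 h, no acid or base
Reagents that add atoms: none
Why: In this aromatic Claisen rearrangement a concerted [3,3] shift through a chair transition state joins the unsubstituted alkene terminus to C8, which is preferred over C6 because the C7–C8 bond of 7-oxygenated benzopyranones has the higher double-bond character (as with 7-allyloxy-coumarins and -chromones), dienone 17 tautomerises to the phenol, the gem-dimethyl group allows the shift at 130 °C, and without acid or base the C2 stereocentre, which can only be lost by retro-oxa-Michael opening, is retained.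

## Compound list
1 | resorcinol | Oc1cccc(O)c1 | starting material
2 | [(2,4-dihydroxyphenyl)methylidene]dimethylammonium chloride | C[N+](C)=Cc1ccc(O)cc1O.[Cl-] | intermediate
3 | 2,4-dihydroxybenzaldehyde | O=Cc1ccc(O)cc1O | intermediate
4 | 2-methylbut-3-en-2-ol | C=CC(C)(C)O | starting material
5 | tert-butyl 2-methylbut-3-en-2-yl carbonate | C=CC(C)(C)OC(=O)OC(C)(C)C | intermediate
6 | 2-hydroxy-4-[(2-methylbut-3-en-2-yl)oxy]benzaldehyde | C=CC(C)(C)Oc1ccc(C=O)c(O)c1 | intermediate
7 | 4-bromophenol | Oc1ccc(Br)cc1 | starting material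
8 | 3-methylbut-2-enal | CC(C)=CC=O | starting material
9 | 6-bromo-4-(2-methylprop-1-en-1-yl)-2-phenyl-4H-1,3,2-benzodioxaborinine (racemic) | CC(C)=CC1OB(c2ccccc2)Oc2ccc(Br)cc12 | intermediate
10 | 4-bromo-6-(3-methylbut-2-en-1-ylidene)cyclohexa-2,4-dien-1-one | O=C1C=CC(Br)=CC1=CC=C(C)C | intermediate
11 | 6-bromo-2,2-dimethyl-2H-chromene | CC1(C)C=Cc2cc(Br)ccc2O1 | intermediate
12 | potassium vinyltrifluoroborate | C=C[B-](F)(F)F.[K+] | starting material
13 | 6-ethenyl-2,2-dimethyl-2H-chromene | C=Cc1ccc2c(c1)C=CC(C)(C)O2 | intermediate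
14 | 2-hydroxy-4-[(2-methylbut-3-en-2-yl)oxy]benzoyl radical | C=CC(C)(C)Oc1ccc([C]=O)c(O)c1 | intermediate
15 | 1-(2,2-dimethyl-2H-chromen-6-yl)-3-{2-hydroxy-4-[(2-methylbut-3-en-2-yl)oxy]phenyl}-3-oxopropyl radical | C=CC(C)(C)Oc1ccc(C(=O)C[CH]c2ccc3c(c2)C=CC(C)(C)O3)c(O)c1 | intermediate
16 | (2S)-2-(2,2-dimethyl-2H-chromen-6-yl)-7-[(2-methylbut-3-en-2-yl)oxy]chroman-4-one | C=CC(C)(C)Oc1ccc2c(c1)O[C@H](c1ccc3c(c1)C=CC(C)(C)O3)CC2=O | intermediate
17 | (2S)-2-(2,2-dimethyl-2H-chromen-6-yl)-8-(3-methylbut-2-en-1-yl)-2,3-dihydro-4H-chromene-4,7(8H)-dione (C8 epimers) | CC(C)=CCC1C(=O)C=CC2=C1O[C@H](c1ccc3c(c1)C=CC(C)(C)O3)CC2=O | intermediate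
18 | (2S)-2-(2,2-dimethyl-2H-chromen-6-yl)-7-hydroxy-8-(3-methylbut-2-en-1-yl)chroman-4-one | CC(C)=CCc1c(O)ccc2c1O[C@H](c1ccc3c(c1)C=CC(C)(C)O3)CC2=O | target

## Count and risks
Total steps: 6. Longest linear sequence: 4 steps (1 → 2 → 5 → 6; the branch 3 → 4 → 5 → 6 is equally long).

**Risk 1, step 5.**
- The para-alkoxybenzyl radical 15 is easily oxidised to a free cation, which would close ring C without stereocontrol.
- Oxidative elimination can give the 2'-hydroxychalcone instead of the flavanone.
- A phenoxide of a second molecule of 6 may couple in place of the internal one.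
- The benzylic, α-oxy C2–H of 16 is the next weakest C–H bond, which is why 6 is kept in excess.

The fallback sets out from 6 and 13 and comes back at 16. The same perester-driven annulation runs through radicals 14 and 15 with no attempt at induction (Cu(MeCN)4PF6, 1,10-phenanthroline, PhCO3tBu, PhCF3, 40 °C). This gives racemic 2-(2,2-dimethyl-2H-chromen-6-yl)-7-[(2-methylbut-3-en-2-yl)oxy]chroman-4-one F1.

The stereocentre is then sorted by kinetic resolution through Noyori asymmetric transfer hydrogenation (RuCl(p-cymene)[(R,R)-TsDPEN] 1 mol %, HCO2H/Et3N 5:2, EtOAc, 20 °C, stopped near 52 % conversion). By the usual quadrant model this catalyst gives the (4R)-alcohol. Hydride attack anti to the 2-aryl group makes the (2R)-ketone the matched substrate. It is reduced to the (2R,4R)-cis-flavan-4-ol F2, while the (2S)-ketone 16 remains and is separated by chromatography.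

**Risk 2, step 6.** Some C6-prenyl isomer may form, the ee may erode slightly at 130 °C, or isoprene may be lost from the tertiary ether.

The fallback sets out from 6 and comes back at 18. The sigmatropic shift is moved ahead of the stereocentre.
- Aldehyde 6 is heated (toluene, 115 °C) and passes through ortho-dienone F3 to 2,4-dihydroxy-3-(3-methylbut-2-en-1-yl)benzaldehyde F4. The chelated 2-OH/CHO pair fixes the ring bonds so that only the carbon between the two oxygens is attacked.
- The free 4-OH is silylated (TBSCl, imidazole, CH2Cl2, 0 °C) to give the 4-O-TBS aldehyde F5.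
- The copper/perester annulation of step 5 with 13 then runs through aroyl radical F6 and benzylic radical F7 to the (2S)-7-O-TBS flavanone F8.
- Buffered fluoride (Bu4NF/AcOH 1:1, THF, 0 °C) frees 18.

The cost is two more steps. The allylic-benzylic CH2 of the prenyl group also now competes for tBuO•, so F5 is used in larger excess.

**Risk 3, step 2.** The electron-poor phenoxide is a good leaving group, so palladium may re-ionise 6 and drain it to the linear O-prenyl ether. The one-pot carbonate formation also leaves extra alkoxide in the flask.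

The fallback sets out from 3 and comes back at 6. The 4-OH of 3 is alkylated with 3-chloro-3-methylbut-1-yne (K2CO3, KI, CuI 5 mol %, acetone, 55 °C) to give 2-hydroxy-4-[(2-methylbut-3-yn-2-yl)oxy]benzaldehyde F9. The alkyne is then semi-hydrogenated (H2 1 atm, Pd/CaCO3 poisoned with Pb(OAc)2, quinoline, EtOAc, 10 °C) to give 6. The tertiary C–O bond is thus made by substitution at a propargylic centre, which cannot isomerise to a linear ether.

## Further compounds
F1 | step 5 | rac-2-(2,2-dimethyl-2H-chromen-6-yl)-7-[(2-methylbut-3-en-2-yl)oxy]chroman-4-one | C=CC(C)(C)Oc1ccc2c(c1)OC(c1ccc3c(c1)C=CC(C)(C)O3)CC2=O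
F2 | step 5 | (2R,4R)-2-(2,2-dimethyl-2H-chromen-6-yl)-7-[(2-methylbut-3-en-2-yl)oxy]chroman-4-ol | C=CC(C)(C)Oc1ccc2c(c1)O[C@@H](c1ccc3c(c1)C=CC(C)(C)O3)C[C@H]2O
F3 | step 6 | 2-hydroxy-3-(3-methylbut-2-en-1-yl)-4-oxocyclohexa-1,5-diene-1-carbaldehyde | CC(C)=CCC1C(=O)C=CC(C=O)=C1O
F4 | step 6 | 2,4-dihydroxy-3-(3-methylbut-2-en-1-yl)benzaldehyde | CC(C)=CCc1c(O)ccc(C=O)c1O
F5 | step 6 | 4-[(tert-butyldimethylsilyl)oxy]-2-hydroxy-3-(3-methylbut-2-en-1-yl)benzaldehyde | CC(C)=CCc1c(O[Si](C)(C)C(C)(C)C)ccc(C=O)c1O
F6 | step 6 | 4-[(tert-butyldimethylsilyl)oxy]-2-hydroxy-3-(3-methylbut-2-en-1-yl)benzoyl radical | CC(C)=CCc1c(O[Si](C)(C)C(C)(C)C)ccc([C]=O)c1O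
F7 | step 6 | 3-{4-[(tert-butyldimethylsilyl)oxy]-2-hydroxy-3-(3-methylbut-2-en-1-yl)phenyl}-1-(2,2-dimethyl-2H-chromen-6-yl)-3-oxopropyl radical | CC(C)=CCc1c(O[Si](C)(C)C(C)(C)C)ccc(C(=O)C[CH]c2ccc3c(c2)C=CC(C)(C)O3)c1O
F8 | step 6 | (2S)-7-[(tert-butyldimethylsilyl)oxy]-2-(2,2-dimethyl-2H-chromen-6-yl)-8-(3-methylbut-2-en-1-yl)chroman-4-one | CC(C)=CCc1c(O[Si](C)(C)C(C)(C)C)ccc2c1O[C@H](c1ccc3c(c1)C=CC(C)(C)O3)CC2=O
F9 | step 2 | 2-hydroxy-4-[(2-methylbut-3-yn-2-yl)oxy]benzaldehyde | C#CC(C)(C)Oc1ccc(C=O)c(O)c1
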